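The numbers in the tables were generated by integration from invented constants; noise was put on by code.

I read these flasks at 30 h, and what I want from that reading is the share of target among the products. Autumn and summer carry the same charges, but autumn feeds the first nucleophile over 10 h, while summer has it in from the start.

| setting | Sunday's | Tuesday's | Thursday's | autumn | summer |
|---|---|---|---|---|---|
| substrate | 0.020 M | 0.020 M | 0.030 M | 0.020 M | 0.020 M |
| first nucleophile | 0.025 M (fed, over 10 h) | 0.038 M (fed, over 10 h) | 0.050 M (fed, over 10 h) | 0.0500 M (fed, over 10 h) | 0.0500 M |
| second nucleophile | 0.021 M | 0.021 M | 0.021 M | 0.0210 M | 0.0210 M |
| remark | run made earlier | run made earlier | run made earlier |  | everything together at the start |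
| time |  |  |  | 30 h | 30 h |

- Sunday's (time / h: target / %, other capture product / %, solvolysis product / %): 5.00: 4, 28, 35; 10.0: 7, 39, 46; 15.0: 6, 37, 51; 20.0: 14, 37, 50; 25.0: 12, 39, 50
- Tuesday's (time / h: target / %, other capture product / %, solvolysis product / %): 5.00: 6, 26, 35; 10.0: 12, 32, 45; 15.0: 13, 36, 44; 20.0: 15, 37, 46; 25.0: 14, 36, 49
- Thursday's (time / h: target / %, other capture product / %, solvolysis product / %): 2.00: 0, 16, 20; 6.00: 9, 27, 38; 12.0: 15, 35, 47; 15.0: 15, 33, 46; 25.0: 18, 31, 48

(each reading ± 1.5 percentage points)

- the numbers in the tables scatter with a standard deviation of 1.5 percentage points
- what may be going on: substrate -> intermediate; intermediate -> solvolysis product; first nucleophile + intermediate -> target; second nucleophile + intermediate -> other capture product; intermediate -> side product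

1. which of the two ends with the higher share of target in all that became target or other capture product or solvolysis product or side product ("neither" if they lie within 2 percentage points) (autumn / summer / neither)
2. share of target in all that became target or other capture product or solvolysis product or side product, autumn
3. share of target in all that became target or other capture product or solvolysis product or side product, summer

Substrate decays first-order, and the products read together show how far it has gone. In Sunday's run they hold 67.0% after 5.00 h, and the logarithm of what remains gives a rate constant of 0.222 h⁻¹. Each intermediate then divides among its paths, and target per solvolysis product, a selectivity, is proportional to the first nucleophile present at that moment. So a feed should be judged by the concentration substrate meets as it decays. Under a steady feed that concentration climbs, then stands. Weighting it by the decay gives the feed rate times a time, 4.02 h: the fraction of substrate gone when the feed ends, divided by the rate constant. For autumn this makes 0.0201 M, the seen concentration: the average first nucleophile met by decaying substrate, leaving aside what capture uses.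

Thursday's run has the same feed rate, hence the same seen concentration, and its target over solvolysis product reads 0.375 at 25.0 h. I take that ratio for autumn. Summer holds 0.0500 M, so I scale the ratio up to 0.933. Other capture product over solvolysis product I read from Tuesday's run, with the same substrate and second nucleophile, as 0.735. Setting side product aside, I reckon 17.8% for autumn and 35.0% for summer.

The forecast, built on “the mean first nucleophile seen during substrate decay”, names summer, with 19% for autumn and 33% for summer. My summer figure stands above its figure, and my autumn figure below.

The flask gives summer: 17.8% for autumn and 36.7% for summer.

    substrate → intermediate (k = 0.230 h⁻¹)
    intermediate → solvolysis product (k = 48.0 h⁻¹)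
    first nucleophile + intermediate → target (k = 1100 L mol⁻¹ h⁻¹)
    second nucleophile + intermediate → other capture product (k = 2100 L mol⁻¹ h⁻¹)
    intermediate → side product (k = 1.80 h⁻¹)

The way the first nucleophile goes in is the main reason: summer's share is 36.7%, and with that difference taken away, the charge being fed as in autumn, it is 17.8%. Autumn's feed shows decaying substrate a seen concentration of 0.0201 M, while summer's substrate meets 0.0500 M from the start. A neighbour flask tests that figure: it is summer's flask with 0.020 M of first nucleophile at the start, matching autumn's seen concentration, and its share of target ends at 18.7% against autumn's 17.8%.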